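## Retrosynthetic overview
1. The O8–acyl bond is cut last (Steglich esterification with silyl-protected p-coumaric acid). C8–H comes from an O11-directed reduction of the guai-1(10)-en-8-one, which places O8 trans to the C7 side chain.
2. Feature used: in the seven-membered ring (C1, C5–C10), the oxygen-bearing C8 and the ring-fusion alkene carbon C1 are spanned only by C9 and C10, and C10 carries CH3-14. Removing this two-carbon unit and joining C1 to C8 leaves a bicyclo[3.3.0]octan-8-one.
3. Key disconnection: C1–C10 and C8–C9 come from a but-2-ynoate added across the C1=C8 silyl enol ether. The resulting cyclobutene then gives up its C1–C8 bond, and the ester left on C9 (an allyl ester) is removed later with palladium.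
4. The enol ether comes from 1,4-hydrosilylation of the C1=C5 enone (sets H5). C7–C11 comes from an acetone aldol, the enone from a Nazarov closure of a dienone made by carbonylative Stille coupling, and C4 from a copper-catalysed asymmetric methyl addition.
5. Ring order: ring A (bought), then the second five-membered ring (C5–C6 bond), then a transient four-membered ring, then the seven-membered ring by expansion.

Key step: step 8

Convention: guaiane numbering is used for all carbocycles. Ring A is C1–C5 with CH3-15 on C4, followed by C6, C7 (C11 side chain), C8 (oxygen), C9 and C10 (CH3-14). β is the face of CH3-15, so the target has H5 α, the C7 side chain β and O8 α.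

Assumption: the remote C4 centre does not bias the flat C7 enolate of the diquinane enone, so the aldol is taken to give both C7 epimers, which are separated. The unwanted epimer can be re-enolised under kinetic conditions, reprotonated and resubmitted.

## Route

Step 1
Reactants: 1 cyclopent-2-en-1-one
Product: 3 (S)-3-methylcyclopent-1-en-1-yl trifluoromethanesulfonate, via methylzinc enolate 2 (not isolated)
Conditions: Cu(OTf)2 (2 mol%), (S,R,R)-phosphoramidite from BINOL and bis(1-phenylethyl)amine (4 mol%), Me2Zn, toluene, −30 °C; then Tf2O, −30 to 0 °C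
Reagents that add atoms: dimethylzinc C[Zn]C; trifluoromethanesulfonic anhydride O=S(=O)(OS(=O)(=O)C(F)(F)F)C(F)(F)F
Why: Copper-catalysed asymmetric conjugate addition sets C4 as (S) under ligand control (the ligand antipode is chosen for that face), and O-triflation of the regiodefined zinc enolate fixes the alkene between C1 and C5, next to the new centre.

Step 2
Reactants: 3 (S)-3-methylcyclopent-1-en-1-yl trifluoromethanesulfonate; 4 tributyl(vinyl)stannane
Product: 5 (S)-1-(3-methylcyclopent-1-en-1-yl)prop-2-en-1-one
Conditions: Pd(PPh3)4 (3 mol%), LiCl, CO (1–3 atm), THF, 50 °C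
Reagents that add atoms: carbon monoxide [C-]#[O+]
Why: Carbonylative Stille coupling, in which oxidative addition of the vinyl triflate to zerovalent palladium, CO insertion (C8) and vinyl transfer from tin (C7, C6) give the cross-conjugated dienone without touching C4.

Step 3
Reactants: 5 (S)-1-(3-methylcyclopent-1-en-1-yl)prop-2-en-1-one
Product: 6 (4S)-4-methylbicyclo[3.3.0]oct-1(5)-en-8-one
Conditions: SnCl4, CH2Cl2, 0 to 23 °C
Reagents that add atoms: none
Why: Nazarov cyclisation, in which the SnCl4-bound pentadienyl cation closes conrotatorily (C5–C6 bond) and the oxyallyl cation loses H5 to give the most substituted ring-fusion enone, with C4 a bystander as long as the mild temperature prevents γ-enolisation.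

Step 4
Reactants: 6 (4S)-4-methylbicyclo[3.3.0]oct-1(5)-en-8-one; 7 acetone
Product: 9 (4S)-7β-(2-hydroxypropan-2-yl)-4-methylbicyclo[3.3.0]oct-1(5)-en-8-one, via lithium dienolate 8 (not isolated)
Conditions: LiN(i-Pr)2, THF, −78 °C; acetone, −78 °C; AcOH quench at −78 °C; chromatographic separation of the C7 epimers
Reagents that add atoms: none
Why: Kinetic α′-deprotonation leaves the γ-proton on C4 alone and the aldol addition to acetone builds C7–C11, the side chain being attached here rather than before the Nazarov step because a C11–O group beside the oxyallyl cation would invite a semipinacol methyl shift or elimination, and the 7β epimer is obtained by separation since the flat enolate has no facial bias.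

Step 5
Reactants: 9 (4S)-7β-(2-hydroxypropan-2-yl)-4-methylbicyclo[3.3.0]oct-1(5)-en-8-one
Product: 10 (4S)-4-methyl-7β-[2-(triethylsilyloxy)propan-2-yl]bicyclo[3.3.0]oct-1(5)-en-8-one
Conditions: Et3SiOTf, 2,6-lutidine, CH2Cl2, −78 to 0 °C
Reagents that add atoms: triethylsilyl trifluoromethanesulfonate CC[Si](CC)(CC)OS(=O)(=O)C(F)(F)F
Why: Silyl triflate silylation of a hindered tertiary alcohol with a non-nucleophilic base, which blocks retro-aldol cleavage and removes the O–H that would consume silane and EtAlCl2 later.

Step 6
Reactants: 10 (4S)-4-methyl-7β-[2-(triethylsilyloxy)propan-2-yl]bicyclo[3.3.0]oct-1(5)-en-8-one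
Product: 11 (4S,5S)-4-methyl-8-(triethylsilyloxy)-7β-[2-(triethylsilyloxy)propan-2-yl]bicyclo[3.3.0]oct-1(8)-ene (H5 α)
Conditions: RhCl(PPh3)3 (2 mol%), Et3SiH, toluene, 60 °C
Reagents that add atoms: triethylsilane CC[SiH](CC)CC
Why: Rhodium-catalysed 1,4-hydrosilylation of an enone with a monohydrosilane puts silicon on O8 and hydrogen on C5, so the enol ether can only be C8=C1, and the metal hydride approaches the α face left open by CH3-15 and the C7 side chain (both β), which sets H5 α.

Step 7
Reactants: 12 but-2-ynoic acid; 13 allyl bromide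
Product: 14 allyl but-2-ynoate
Conditions: K2CO3, DMF, 23 °C
Reagents that add atoms: none
Why: Carboxylate O-alkylation (SN2), the allyl ester being chosen because zerovalent palladium removes it at room temperature, whereas a thermal Krapcho removal of a methyl ester would endanger the aldol-type C7–C11 unit and the non-conjugated C1=C10 alkene.

Step 8
Reactants: 11 (4S,5S)-4-methyl-8-(triethylsilyloxy)-7β-[2-(triethylsilyloxy)propan-2-yl]bicyclo[3.3.0]oct-1(8)-ene; 14 allyl but-2-ynoate
Product: 16 allyl (4S,5S)-8,11-bis(triethylsilyloxy)guaia-1(10),8-diene-9-carboxylate (side chain 7β), via cyclobutene 15 (not isolated)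
Conditions: EtAlCl2 (1.0 equiv), CH2Cl2, −78 to 23 °C; Et3N, then aq NaHCO3
Reagents that add atoms: none
Why: Proposed new method: EtAlCl2 binds the ester carbonyl of 14, the nucleophilic enol carbon C1 of 11 adds to the methyl-bearing β-carbon (C1–C10), and the aluminium allenolate collapses through C9 onto the silyloxocarbenium carbon C8 (C8–C9), so the four-membered ring closes stepwise by collapse of a 1,4-zwitterion to give cyclobutene 15 on the convex α face. In 15 the C1–C8 bond has the donor O8 at one end and is vinylogously tied to the Lewis-acid-bound ester at the other, so it breaks heterolytically and relaxes to the C1=C10/C8=C9 diene; the seven-membered ring thus arises by expansion of the five-membered ketone ring (scission of the bond shared by the four- and five-membered rings) and not by cyclisation, and the stepwise path matters because a concerted conrotatory opening would place a trans alkene in that ring. The closest known reactions are the Lewis-acid-promoted (2+2) cycloadditions of silyl enol ethers with propiolates and the two-carbon ring expansion of cyclic enamines with alkynoates; untested is the pairing of a β-methyl ynoate with a fully substituted enol ether, which must create a quaternary C1 beside a fully substituted alkene carbon. C1 and C8 are stereogenic only in 15 (cis fusion imposed by the small ring) and return to sp2, so no lasting stereocentre is made and C4, C5 and C7 are untouched. The step needs C1 and not C7 as the nucleophile, which the enol ether position fixed in step 6 secures, and bonding at the ynoate β-carbon, which the ester polarisation secures, while EtAlCl2 also scavenges adventitious HCl and so shields the enol ether and the tertiary C11–OSiEt3 group.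

Step 9
Reactants: 16 allyl (4S,5S)-8,11-bis(triethylsilyloxy)guaia-1(10),8-diene-9-carboxylate
Product: 17 allyl (4S,5S)-8-oxo-11-(triethylsilyloxy)guai-1(10)-ene-9-carboxylate (side chain 7β; drawn as its chelated C8=C9 enol)
Conditions: Bu4NF (1.0 equiv), AcOH (1.2 equiv), THF, −40 °C
Reagents that add atoms: none
Why: Chemoselective desilylation, since fluoride attacks the enol silane first (it expels a stabilised β-keto ester enolate) while the hindered tertiary O11 silyl ether reacts far more slowly, and the acetic acid buffer prevents base-induced retro-aldol or alkene migration.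

Step 10
Reactants: 17 allyl (4S,5S)-8-oxo-11-(triethylsilyloxy)guai-1(10)-ene-9-carboxylate
Product: 19 (4S,5S)-11-(triethylsilyloxy)guai-1(10)-en-8-one (side chain 7β), via β-keto acid 18 (not isolated)
Conditions: Pd(PPh3)4 (5 mol%), morpholine, THF, 23 °C
Reagents that add atoms: none
Why: Tsuji–Trost-type deallylation, in which zerovalent palladium ionises the allyl ester, morpholine takes up the allyl group, the β-keto acid loses CO2 at room temperature and the dienol is protonated at C9 so that C1=C10 stays out of conjugation, while C7 is safe because its configuration (side chain pseudo-equatorial, cis-1,3 to the C5–C4 bond) is also the thermodynamic one.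

Step 11
Reactants: 19 (4S,5S)-11-(triethylsilyloxy)guai-1(10)-en-8-one
Product: 20 (4S,5S)-11-hydroxyguai-1(10)-en-8-one (side chain 7β)
Conditions: HF·pyridine, pyridine, THF, 0 to 23 °C
Reagents that add atoms: none
Why: Acidic fluoride cleavage of the tertiary triethylsilyl ether, chosen because basic fluoride would promote retro-aldol loss of acetone from the β-hydroxy ketone.

Step 12
Reactants: 20 (4S,5S)-11-hydroxyguai-1(10)-en-8-one
Product: 21 (4S,5S,7S,8S)-guai-1(10)-ene-8,11-diol (8α-OH, side chain 7β)
Conditions: Me4NBH(OAc)3, MeCN–AcOH, −30 °C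
Reagents that add atoms: none
Why: Evans–Saksena hydroxyl-directed reduction, in which boron binds O11 and hydride is delivered through a chair-like six-membered transition state with ring carbon C6 axial (avoiding both C11 methyl groups), which corresponds to axial attack on the conformer with the pseudo-equatorial side chain and should set C8 with O8 α, trans to C7.

Step 13
Reactants: 22 (E)-p-coumaric acid
Product: 24 (E)-3-[4-(tert-butyldimethylsilyloxy)phenyl]prop-2-enoic acid, via bis-silyl derivative 23 (not isolated)
Conditions: t-BuMe2SiCl (2.2 equiv), imidazole, DMF, 23 °C; then AcOH–THF–H2O, 23 °C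
Reagents that add atoms: tert-butyldimethylsilyl chloride CC(C)(C)[Si](C)(C)Cl
Why: Silylation of both acidic O–H groups followed by selective hydrolysis of the far more labile silyl ester leaves only the phenol masked, so it cannot compete as a nucleophile in the esterification.

Step 14
Reactants: 21 (4S,5S,7S,8S)-guai-1(10)-ene-8,11-diol; 24 (E)-3-[4-(tert-butyldimethylsilyloxy)phenyl]prop-2-enoic acid
Product: 25 (4S,5S,7S,8S)-11-hydroxyguai-1(10)-en-8-yl (E)-3-[4-(tert-butyldimethylsilyloxy)phenyl]prop-2-enoate
Conditions: DCC, DMAP (cat.), CH2Cl2, 0 to 23 °C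
Reagents that add atoms: none
Why: Steglich esterification, in which the DMAP-activated acyl group reaches only the secondary O8–H because the tertiary O11–H is too hindered, and no stereocentre is touched.

Step 15
Reactants: 25 (4S,5S,7S,8S)-11-hydroxyguai-1(10)-en-8-yl (E)-3-[4-(tert-butyldimethylsilyloxy)phenyl]prop-2-enoate
Product: 26 (4S,5S,7S,8S)-11-hydroxyguai-1(10)-en-8-yl (E)-p-coumarate (target)
Conditions: Bu4NF, AcOH, THF, 0 °C
Reagents that add atoms: none
Why: Fluoride cleavage of the aryl silyl ether is fast because phenoxide leaves silicon easily, and the acetic acid buffer keeps the cinnamate ester from migrating or hydrolysing.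

## Compound list
1 | cyclopent-2-en-1-one | O=C1C=CCC1 | starting material
2 | methylzinc (S)-3-methylcyclopent-1-en-1-olate | C[C@H]1CCC(O[Zn]C)=C1 | intermediate
3 | (S)-3-methylcyclopent-1-en-1-yl trifluoromethanesulfonate | C[C@H]1CCC(OS(=O)(=O)C(F)(F)F)=C1 | intermediate
4 | tributyl(vinyl)stannane | C=C[Sn](CCCC)(CCCC)CCCC | starting material
5 | (S)-1-(3-methylcyclopent-1-en-1-yl)prop-2-en-1-one | C[C@H]1CCC(C(=O)C=C)=C1 | intermediate
6 | (4S)-4-methylbicyclo[3.3.0]oct-1(5)-en-8-one | C[C@H]1CCC2=C1CCC2=O | intermediate
7 | acetone | CC(C)=O | starting material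
8 | lithium C7=C8 dienolate of 6 | C[C@H]1CCC2=C1CC=C2O[Li] | intermediate
9 | (4S)-7β-(2-hydroxypropan-2-yl)-4-methylbicyclo[3.3.0]oct-1(5)-en-8-one | C[C@H]1CCC2=C1C[C@H](C(C)(C)O)C2=O | intermediate
10 | O11-triethylsilyl ether of 9 | C[C@H]1CCC2=C1C[C@H](C(C)(C)O[Si](CC)(CC)CC)C2=O | intermediate
11 | ring-fusion (C8=C1) triethylsilyl enol ether, H5 α, CH3-15 β, side chain 7β | CC[Si](CC)(CC)OC1=C2CC[C@H](C)[C@@H]2C[C@@H]1C(C)(C)O[Si](CC)(CC)CC | intermediate
12 | but-2-ynoic acid | CC#CC(=O)O | starting material
13 | allyl bromide | C=CCBr | starting material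
14 | allyl but-2-ynoate | CC#CC(=O)OCC=C | intermediate
15 | cyclobutene C1–C10(CH3)=C9(CO2allyl)–C8(OSiEt3), fused on the α face of the C1–C8 bond | CC1=C(C(=O)OCC=C)[C@]2(O[Si](CC)(CC)CC)[C@@H](C(C)(C)O[Si](CC)(CC)CC)C[C@H]3[C@@H](C)CC[C@@]123 | intermediate
16 | allyl 8,11-bis(triethylsilyloxy)guaia-1(10),8-diene-9-carboxylate | CC1=C2CC[C@H](C)[C@@H]2C[C@H](C(C)(C)O[Si](CC)(CC)CC)C(O[Si](CC)(CC)CC)=C1C(=O)OCC=C | intermediate
17 | allyl 8-oxo-11-(triethylsilyloxy)guai-1(10)-ene-9-carboxylate (enol form drawn) | CC1=C2CC[C@H](C)[C@@H]2C[C@H](C(C)(C)O[Si](CC)(CC)CC)C(O)=C1C(=O)OCC=C | intermediate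
18 | corresponding β-keto acid (enol form drawn) | CC1=C2CC[C@H](C)[C@@H]2C[C@H](C(C)(C)O[Si](CC)(CC)CC)C(O)=C1C(=O)O | intermediate
19 | 11-(triethylsilyloxy)guai-1(10)-en-8-one | CC1=C2CC[C@H](C)[C@@H]2C[C@H](C(C)(C)O[Si](CC)(CC)CC)C(=O)C1 | intermediate
20 | 11-hydroxyguai-1(10)-en-8-one | CC1=C2CC[C@H](C)[C@@H]2C[C@H](C(C)(C)O)C(=O)C1 | intermediate
21 | (4S,5S,7S,8S)-guai-1(10)-ene-8,11-diol | CC1=C2CC[C@H](C)[C@@H]2C[C@H](C(C)(C)O)[C@@H](O)C1 | intermediate
22 | (E)-p-coumaric acid | O=C(O)/C=C/c1ccc(O)cc1 | starting material
23 | tert-butyldimethylsilyl (E)-4-(tert-butyldimethylsilyloxy)cinnamate | CC(C)(C)[Si](C)(C)OC(=O)/C=C/c1ccc(O[Si](C)(C)C(C)(C)C)cc1 | intermediate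
24 | (E)-4-(tert-butyldimethylsilyloxy)cinnamic acid | O=C(O)/C=C/c1ccc(O[Si](C)(C)C(C)(C)C)cc1 | intermediate
25 | O-silylated target | CC1=C2CC[C@H](C)[C@@H]2C[C@H](C(C)(C)O)[C@@H](OC(=O)/C=C/c2ccc(O[Si](C)(C)C(C)(C)C)cc2)C1 | intermediate
26 | CNP0403230.1 | CC1=C2CC[C@H](C)[C@@H]2C[C@H](C(C)(C)O)[C@@H](OC(=O)/C=C/c2ccc(O)cc2)C1 | target

Total step count: 15.
Longest linear sequence: 13 (steps 1–6, 8–12, 14, 15).

## Steps most likely to fail

**Step 8.**
- What may go wrong: bond formation between the fully substituted enol carbon and the methyl-bearing alkyne carbon may be sterically refused. Silyl transfer within the zwitterion may end in an open Michael-type addition instead of ring closure. The cyclobutene may resist opening, or the Lewis acid may ionise the C11–O bond.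
- Fallback (known chemistry, from 11, returning at 19): the same C1–C8 insertion is done with a ketene.
  - Dichloroketene (Cl2CHCOCl, Et3N, hexane) adds to the α face of 11 to give the dichlorocyclobutanone F1. Its carbonyl carbon becomes C10 on C1 and its CCl2 carbon becomes C9 on C8.
  - Zn, NH4Cl, MeOH gives the cyclobutanone F2.
  - MeMgBr/CeCl3 (THF, −78 °C) brings in CH3-14 to give the tertiary cyclobutanol F3. Its C10 configuration is of no consequence because C10 becomes sp2.
  - MsCl/Et3N gives the mesylate F4. This should undergo a silyloxy-assisted Grob fragmentation (push from O8, scission of C1–C8, formation of C1=C10, loss of mesylate) directly to 19.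
  - The competing scission of C8–C9 is disfavoured because it would give the less substituted alkene and keep the strained ring fusion.

**Step 4.**
- What may go wrong: there is no facial selectivity at C7 on the flat enolate, the epimers may be hard to separate, and acetone may transfer a proton instead of adding.
- Fallback (from 6, returning at 20): the side chain is postponed until the seven-membered ring exists.
  - Hydrosilylation of 6 as in step 6, with only CH3-15 now governing the face, gives the enol ether F5.
  - Ring expansion with 14 as in step 8 gives the diene ester F6, and desilylation as in step 9 gives the β-keto ester F7.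
  - Double deprotonation (LiN(i-Pr)2, 2.2 equiv, THF, −78 to 0 °C) and addition of acetone at the more reactive C7 terminus (γ-aldol of a β-keto ester dianion) gives the hydroxy β-keto ester F8.
  - Here the reversible aldol and the epimerisable C7 should let the pseudo-equatorial 7β side chain accumulate.
  - Deallylation and decarboxylation as in step 10 then gives 20.

**Step 12.**
- What may go wrong: hydride may be delivered to the wrong face of the flexible seven-membered ketone, or retro-aldol loss of acetone may occur from the free β-hydroxy ketone.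
- Fallback (from 19, returning at 26): the opposite alcohol is made on purpose and then inverted.
  - LiBH(s-Bu)3 (THF, −78 °C) attacks 19 equatorially, away from the side chain, to give the 8β-alcohol F9.
  - Mitsunobu esterification with 24 (PPh3, DIAD, toluene) inverts C8 to give the doubly silylated 8α-ester F10.
  - HF·pyridine removes both silyl groups to give 26.

## Further compounds
F1 | step 8 | 9,9-dichloro-10-oxocyclobutane adduct of 11 (α-face fused) | O=C1C(Cl)(Cl)[C@]2(O[Si](CC)(CC)CC)[C@@H](C(C)(C)O[Si](CC)(CC)CC)C[C@H]3[C@@H](C)CC[C@@]123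
F2 | step 8 | dechlorinated cyclobutanone | O=C1C[C@]2(O[Si](CC)(CC)CC)[C@@H](C(C)(C)O[Si](CC)(CC)CC)C[C@H]3[C@@H](C)CC[C@@]123
F3 | step 8 | 10-methyl tertiary cyclobutanol | C[C@@]1(O)C[C@]2(O[Si](CC)(CC)CC)[C@@H](C(C)(C)O[Si](CC)(CC)CC)C[C@H]3[C@@H](C)CC[C@@]123
F4 | step 8 | methanesulfonate of F3 | C[C@@]1(OS(C)(=O)=O)C[C@]2(O[Si](CC)(CC)CC)[C@@H](C(C)(C)O[Si](CC)(CC)CC)C[C@H]3[C@@H](C)CC[C@@]123
F5 | step 4 | ring-fusion triethylsilyl enol ether without side chain | CC[Si](CC)(CC)OC1=C2CC[C@H](C)[C@@H]2CC1
F6 | step 4 | allyl 8-(triethylsilyloxy)-hydroazulene-1(10),8-diene-9-carboxylate without side chain | CC1=C2CC[C@H](C)[C@@H]2CCC(O[Si](CC)(CC)CC)=C1C(=O)OCC=C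
F7 | step 4 | corresponding β-keto ester (enol form drawn) | CC1=C2CC[C@H](C)[C@@H]2CCC(O)=C1C(=O)OCC=C
F8 | step 4 | allyl 11-hydroxy-8-oxoguai-1(10)-ene-9-carboxylate, side chain 7β (enol form drawn) | CC1=C2CC[C@H](C)[C@@H]2C[C@H](C(C)(C)O)C(O)=C1C(=O)OCC=C
F9 | step 12 | 11-(triethylsilyloxy)guai-1(10)-en-8β-ol | CC1=C2CC[C@H](C)[C@@H]2C[C@H](C(C)(C)O[Si](CC)(CC)CC)[C@H](O)C1
F10 | step 12 | 11-O-triethylsilyl, phenol-O-tert-butyldimethylsilyl 8α-ester | CC1=C2CC[C@H](C)[C@@H]2C[C@H](C(C)(C)O[Si](CC)(CC)CC)[C@@H](OC(=O)/C=C/c2ccc(O[Si](C)(C)C(C)(C)C)cc2)C1
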